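**Retrosynthetic overview**
- 17 ⇐ 16 by cleavage of the two aryl silyl ethers; 16 ⇐ aldol union of the (R)-lactone 12 with O-silyl vanillin 7 (C3–C1' bond, sets C3 and the carbinol carbon).
- 12 ⇐ 10 by enantioselective Baeyer–Villiger ring expansion of the prochiral cyclobutanone (four-membered carbocycle → five-membered lactone; sets C4). This is the only ring-forming event.
- 10 ⇐ Negishi coupling of the zinc reagent from 3-(bromomethyl)cyclobutanone 8 with aryl bromide 4; 7 ⇐ formylation of the same bromide 4.
- 4 ⇐ guaiacol 2 (para-bromination, silylation) ⇐ catechol 1 (mono-O-methylation). Both aryl rings come from 1; the cyclobutane is bought in 8.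

Assumption: the SMILES is read as (3S,4R)-3-[(S)-hydroxy(4-hydroxy-3-methoxyphenyl)methyl]-4-[(4-hydroxy-3-methoxyphenyl)methyl]oxolan-2-one, i.e. 3,4-trans (as in matairesinol) with a syn (erythro) relationship between C3 and the carbinol carbon. TBS = tert-butyldimethylsilyl, TBSO = tert-butyldimethylsilyloxy. The antipode of the Baeyer–Villiger ligand that gives the (R)-lactone is fixed in a pilot run by the sign of optical rotation against known (R)-4-(arylmethyl)butyrolactones.

**Step 1**
Reactants: 1 catechol (benzene-1,2-diol)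
Product: 2 guaiacol (2-methoxyphenol)
Conditions: MeI (1.0 equiv), K2CO3 (1.0 equiv), acetone, reflux; acid–base extraction, distillation
Reagents that add atoms: iodomethane, CI
Why: Williamson ether synthesis in which the hydrogen-bond-stabilised catechol monoanion is alkylated once by limiting iodomethane, and guaiacol is separated from veratrole (base-insoluble) and catechol (water-soluble) by extraction.

**Step 2**
Reactants: 2 guaiacol
Product: 4 4-bromo-2-methoxy-1-(tert-butyldimethylsilyloxy)benzene, via 4-bromo-2-methoxyphenol 3 (not isolated)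
Conditions: NBS (1.0 equiv), DMF, −10 °C to rt; then imidazole (3 equiv), TBSCl (1.3 equiv), rt
Reagents that add atoms: N-bromosuccinimide, O=C1CCC(=O)N1Br; tert-butyldimethylsilyl chloride, CC(C)(C)[Si](C)(C)Cl
Why: Electrophilic aromatic bromination with NBS in DMF goes para to the free hydroxyl (the stronger director), and the phenol is then silylated in the same flask under imidazole/TBSCl conditions, so bromine ends para to the silyloxy and meta to the methoxy group.

**Step 3**
Reactants: 4 4-bromo-2-methoxy-1-(tert-butyldimethylsilyloxy)benzene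
Product: 7 4-(tert-butyldimethylsilyloxy)-3-methoxybenzaldehyde, via aryllithium 5 (not isolated), via lithium hemiaminolate 6 (not isolated)
Conditions: n-BuLi (1.05 equiv), THF, −78 °C; DMF (1.5 equiv), −78 to 0 °C; aq NH4Cl
Reagents that add atoms: N,N-dimethylformamide, CN(C)C=O
Why: Bromine–lithium exchange followed by Bouveault-type formylation, in which the tetrahedral adduct 6 survives until the aqueous quench and so prevents over-addition.

**Step 4**
Reactants: 8 3-(bromomethyl)cyclobutan-1-one; 4 4-bromo-2-methoxy-1-(tert-butyldimethylsilyloxy)benzene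
Product: 10 3-[[4-(tert-butyldimethylsilyloxy)-3-methoxyphenyl]methyl]cyclobutan-1-one, via organozinc bromide 9 (not isolated)
Conditions: 8 (1.4 equiv), Zn dust (TMSCl/1,2-dibromoethane-activated), LiCl, THF, 50 °C; then 4, Pd(OAc)2 (2 mol%), SPhos (4 mol%), THF, 25–40 °C
Reagents that add atoms: none
Why: Negishi cross-coupling in which LiCl-assisted zinc insertion gives a ketone-tolerant primary alkylzinc that transmetalates to the arylpalladium bromide formed from zerovalent palladium and 4, with SPhos favouring reductive elimination over β-hydride or β-carbon elimination.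

**Step 5**
Reactants: 10 3-[[4-(tert-butyldimethylsilyloxy)-3-methoxyphenyl]methyl]cyclobutan-1-one
Product: 12 (4R)-4-[[4-(tert-butyldimethylsilyloxy)-3-methoxyphenyl]methyl]oxolan-2-one, via Criegee adduct 11 (not isolated)
Conditions: Sc(OTf)3 (5 mol%), C2-symmetric amino-acid-derived N,N′-dioxide bis(anilide) ligand (6 mol%, antipode giving R), mCPBA (1.2 equiv), EtOAc, −20 °C; aq Na2S2O3/NaHCO3
Reagents that add atoms: 3-chloroperoxybenzoic acid, OOC(=O)c1cccc(Cl)c1
Why: Catalytic enantioselective Baeyer–Villiger ring expansion in which the peracid adds to the strained ketone on the chiral trivalent scandium centre to give Criegee adduct 11, and the catalyst selects which enantiotopic ring CH2 lies antiperiplanar to the O–O bond and undergoes the 1,2-shift to oxygen, desymmetrising the cyclobutanone and setting C4 as R.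

**Step 6**
Reactants: 12 (4R)-4-[[4-(tert-butyldimethylsilyloxy)-3-methoxyphenyl]methyl]oxolan-2-one; 7 4-(tert-butyldimethylsilyloxy)-3-methoxybenzaldehyde
Product: 16 (3S,4R)-3-[(S)-[4-(tert-butyldimethylsilyloxy)-3-methoxyphenyl](hydroxy)methyl]-4-[[4-(tert-butyldimethylsilyloxy)-3-methoxyphenyl]methyl]oxolan-2-one, via lithium enolate 13 (not isolated), via chlorozirconocene enolate 14 (not isolated), via zirconium aldolate 15 (not isolated)
Conditions: LiN(i-Pr)2 (1.1 equiv), THF, −78 °C; Cp2ZrCl2 (1.2 equiv), −78 to −40 °C; 7 (1.2 equiv), −78 to −40 °C; pH 7 buffer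
Reagents that add atoms: none
Why: Proposed new method: lithium-to-zirconium transmetalation gives the O-bound chlorozirconocene enolate 14 of a butyrolactone whose ring locks the E(O) geometry; the two cyclopentadienyl ligands on tetravalent zirconium disfavour the chair Zimmerman–Traxler arrangement (which would give the anti adduct) and route C–C bond formation through a boat-like or open transition state, so the enolate gives the syn (erythro) aldolate 15, while the C4 arylmethyl group shields one enolate face so the aldehyde adds trans to it, which together set C3 as S and the carbinol carbon as S; the closest known reaction type is the syn-selective aldol addition of zirconocene enolates of acyclic esters, amides and cyclic ketones, which to my knowledge has not been shown for a 4-substituted butyrolactone enolate, whose lithium enolate gives roughly 1:1 carbinol epimers.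

**Step 7**
Reactants: 16 (3S,4R)-3-[(S)-[4-(tert-butyldimethylsilyloxy)-3-methoxyphenyl](hydroxy)methyl]-4-[[4-(tert-butyldimethylsilyloxy)-3-methoxyphenyl]methyl]oxolan-2-one
Product: 17 (3S,4R)-3-[(S)-hydroxy(4-hydroxy-3-methoxyphenyl)methyl]-4-[(4-hydroxy-3-methoxyphenyl)methyl]oxolan-2-one
Conditions: Bu4NF (2.4 equiv), AcOH (2.6 equiv), THF, 0 °C
Reagents that add atoms: none
Why: Fluoride-mediated cleavage of both aryl silyl ethers under acetic acid buffering, which keeps the medium near neutral so the β-hydroxy lactone undergoes neither retro-aldol cleavage, quinone-methide elimination nor acid-induced cyclisation, and no stereocentre is touched.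

**Compound list**
1 | catechol (benzene-1,2-diol) | Oc1ccccc1O | starting material
2 | guaiacol (2-methoxyphenol) | COc1ccccc1O | intermediate
3 | 4-bromo-2-methoxyphenol | COc1cc(Br)ccc1O | intermediate
4 | 4-bromo-2-methoxy-1-(tert-butyldimethylsilyloxy)benzene | COc1cc(Br)ccc1O[Si](C)(C)C(C)(C)C | intermediate
5 | [4-(tert-butyldimethylsilyloxy)-3-methoxyphenyl]lithium | [Li]c1ccc(O[Si](C)(C)C(C)(C)C)c(OC)c1 | intermediate
6 | lithium [4-(tert-butyldimethylsilyloxy)-3-methoxyphenyl](dimethylamino)methanolate | [Li]OC(N(C)C)c1ccc(O[Si](C)(C)C(C)(C)C)c(OC)c1 | intermediate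
7 | 4-(tert-butyldimethylsilyloxy)-3-methoxybenzaldehyde | O=Cc1ccc(O[Si](C)(C)C(C)(C)C)c(OC)c1 | intermediate
8 | 3-(bromomethyl)cyclobutan-1-one | O=C1CC(CBr)C1 | starting material
9 | [(3-oxocyclobutyl)methyl]zinc bromide | O=C1CC(C[Zn]Br)C1 | intermediate
10 | 3-[[4-(tert-butyldimethylsilyloxy)-3-methoxyphenyl]methyl]cyclobutan-1-one | COc1cc(CC2CC(=O)C2)ccc1O[Si](C)(C)C(C)(C)C | intermediate
11 | Criegee adduct: 1-hydroxy-3-[[4-(tert-butyldimethylsilyloxy)-3-methoxyphenyl]methyl]cyclobutyl 3-chloroperoxybenzoate | COc1cc(CC2CC(O)(OOC(=O)c3cccc(Cl)c3)C2)ccc1O[Si](C)(C)C(C)(C)C | intermediate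
12 | (4R)-4-[[4-(tert-butyldimethylsilyloxy)-3-methoxyphenyl]methyl]oxolan-2-one | COc1cc(C[C@H]2COC(=O)C2)ccc1O[Si](C)(C)C(C)(C)C | intermediate
13 | lithium enolate of 12 (4R) | COc1cc(C[C@H]2COC(O[Li])=C2)ccc1O[Si](C)(C)C(C)(C)C | intermediate
14 | chlorobis(cyclopentadienyl)zirconium enolate of 12 (4R) | COc1cc(C[C@H]2COC(O[Zr+2]Cl)=C2)ccc1O[Si](C)(C)C(C)(C)C.c1cc[cH-]c1.c1cc[cH-]c1 | intermediate
15 | chlorobis(cyclopentadienyl)zirconium aldolate of 16 (3S,4R, carbinol S) | COc1cc(C[C@H]2COC(=O)[C@@H]2[C@H](O[Zr+2]Cl)c2ccc(O[Si](C)(C)C(C)(C)C)c(OC)c2)ccc1O[Si](C)(C)C(C)(C)C.c1cc[cH-]c1.c1cc[cH-]c1 | intermediate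
16 | (3S,4R)-3-[(S)-[4-(tert-butyldimethylsilyloxy)-3-methoxyphenyl](hydroxy)methyl]-4-[[4-(tert-butyldimethylsilyloxy)-3-methoxyphenyl]methyl]oxolan-2-one | COc1cc(C[C@H]2COC(=O)[C@@H]2[C@H](O)c2ccc(O[Si](C)(C)C(C)(C)C)c(OC)c2)ccc1O[Si](C)(C)C(C)(C)C | intermediate
17 | (3S,4R)-3-[(S)-hydroxy(4-hydroxy-3-methoxyphenyl)methyl]-4-[(4-hydroxy-3-methoxyphenyl)methyl]oxolan-2-one | COc1cc(C[C@H]2COC(=O)[C@@H]2[C@H](O)c2ccc(O)c(OC)c2)ccc1O | target

**Step count and risks**
Total steps: 7. Longest linear sequence: 6 (steps 1, 2, 4, 5, 6, 7); step 3 is a branch from 4.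

Most likely to fail:

1. Step 6 (the proposed new aldol). The zirconium enolate may react sluggishly with the electron-rich aldehyde, or the syn:anti ratio may be low. The fallback uses known chemistry, sets out from 12 (with 7) and comes back at 16. The lithium enolate 13 (LiN(i-Pr)2, THF, −78 °C) is treated with 7 without transmetalation, which gives 16 together with its carbinol epimer (3S,4R)-3-[(R)-[4-(TBSO)-3-methoxyphenyl](hydroxy)methyl]-4-[[4-(TBSO)-3-methoxyphenyl]methyl]oxolan-2-one F5, both 3,4-trans. The unseparated mixture is oxidised with Dess–Martin periodinane (CH2Cl2, NaHCO3) to the single keto lactone (3S,4R)-3-[4-(TBSO)-3-methoxybenzoyl]-4-[[4-(TBSO)-3-methoxyphenyl]methyl]oxolan-2-one F6. Reduction of F6 with Zn(BH4)2 (Et2O, −78 to −20 °C) under chelation control (zinc bridges the ketone and lactone carbonyls; hydride enters from the face of the C3–H) returns the syn alcohol 16. This costs two extra steps.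

2. Step 5 (enantioselectivity of the ring expansion). Uncatalysed peracid oxidation of the strained ketone and the flexible CH2Ar substituent may hold the ee near 85–90%. The fallback replaces the peracid/Lewis acid desymmetrisation by a flavoenzyme/O2 desymmetrisation on the free phenol; it sets out from 10 and comes back at 12. Bu4NF/AcOH gives 3-[(4-hydroxy-3-methoxyphenyl)methyl]cyclobutan-1-one F3. E. coli whole cells expressing a Baeyer–Villiger monooxygenase (air, glucose, buffer pH 7–8, 25 °C) give (4R)-4-[(4-hydroxy-3-methoxyphenyl)methyl]oxolan-2-one F4; the cyclohexanone- and cyclopentanone-monooxygenase families are enantiocomplementary on 3-benzylcyclobutanones, and the (R)-selective one is used. TBSCl/imidazole (DMF) then returns 12.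

3. Step 4 (Negishi coupling). The (3-oxocyclobutyl)methyl radical formed transiently during zinc insertion can ring-open to an α-keto radical, and the alkylpalladium can undergo β-carbon elimination. The fallback builds the four-membered ring instead of buying it; it sets out from 4 and comes back at 10. Aryllithium 5 (n-BuLi, THF, −78 °C) is allylated with allyl bromide (CuBr·SMe2 cat.) to 4-allyl-2-methoxy-1-(TBSO)benzene F1. A [2+2] cycloaddition with dichloroketene (Cl3CCOCl, Zn/Cu couple, Et2O) gives 2,2-dichloro-3-[[4-(TBSO)-3-methoxyphenyl]methyl]cyclobutan-1-one F2. Zn/AcOH dechlorination gives 10. This costs two extra steps.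

**Further compounds**
F1 | step 4 | 4-allyl-2-methoxy-1-(tert-butyldimethylsilyloxy)benzene | C=CCc1ccc(O[Si](C)(C)C(C)(C)C)c(OC)c1
F2 | step 4 | 2,2-dichloro-3-[[4-(tert-butyldimethylsilyloxy)-3-methoxyphenyl]methyl]cyclobutan-1-one (racemic) | O=C1CC(Cc2ccc(O[Si](C)(C)C(C)(C)C)c(OC)c2)C1(Cl)Cl
F3 | step 5 | 3-[(4-hydroxy-3-methoxyphenyl)methyl]cyclobutan-1-one | COc1cc(CC2CC(=O)C2)ccc1O
F4 | step 5 | (4R)-4-[(4-hydroxy-3-methoxyphenyl)methyl]oxolan-2-one | COc1cc(C[C@H]2COC(=O)C2)ccc1O
F5 | step 6 | (3S,4R)-3-[(R)-[4-(tert-butyldimethylsilyloxy)-3-methoxyphenyl](hydroxy)methyl]-4-[[4-(tert-butyldimethylsilyloxy)-3-methoxyphenyl]methyl]oxolan-2-one | COc1cc(C[C@H]2COC(=O)[C@@H]2[C@@H](O)c2ccc(O[Si](C)(C)C(C)(C)C)c(OC)c2)ccc1O[Si](C)(C)C(C)(C)C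
F6 | step 6 | (3S,4R)-3-[4-(tert-butyldimethylsilyloxy)-3-methoxybenzoyl]-4-[[4-(tert-butyldimethylsilyloxy)-3-methoxyphenyl]methyl]oxolan-2-one | COc1cc(C[C@H]2COC(=O)[C@@H]2C(=O)c2ccc(O[Si](C)(C)C(C)(C)C)c(OC)c2)ccc1O[Si](C)(C)C(C)(C)C
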